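| flask | starting complex | incoming ligand | remark | time |
|---|---|---|---|---|
| north | 0.35 M | 3 equiv | run made earlier |  |
| east | 0.55 M | 3 equiv | run made earlier |  |
| north-east | 0.25 M | 6 equiv | run made earlier |  |
| flask | 0.25 M | 3.00 equiv |  | 3.0 d |

| run | time / h | complex with one exchanged / % | complex with three exchanged / % |
|---|---|---|---|
| north | 2.50 | 20 | 26 |
| north | 6.00 | 9 | 40 |
| north | 12.0 | 4 | 57 |
| north | 20.0 | 2 | 68 |
| north | 25.0 | 0 | 76 |
| north | 30.0 | 0 | 77 |
| north | 40.0 | 0 | 83 |
| east | 3.00 | 7 | 41 |
| east | 5.00 | 3 | 49 |
| east | 8.00 | 4 | 60 |
| east | 12.0 | 1 | 68 |
| east | 20.0 | 1 | 80 |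
| east | 30.0 | 0 | 83 |
| east | 40.0 | 0 | 88 |
| north-east | 3.00 | 1 | 69 |
| north-east | 6.00 | 2 | 88 |
| north-east | 12.0 | 0 | 95 |
| north-east | 25.0 | 2 | 101 |
| north-east | 40.0 | 0 | 100 |

(standard deviation of a reading: 1.5 percentage points)



- equivalents of incoming ligand to starting complex, everything else as given, that leave most complex with one exchanged at 3.0 d
- the amount of complex with one exchanged then, in percent of the starting complex charged
- the amount of complex with one exchanged with the amounts as given

1. After 40.0 h, the north-east run on 6 equiv shows 100% complex with three exchanged, more than the 83% of the north run on 3 equiv. That run reaches the full exchange of 3 sites per complex, so 3.00 equiv is one incoming ligand per site.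

2. Let p be the filled share of sites, which is the charge over 3.00 equiv once the incoming ligand is taken up. If uptake falls on sites by chance (a statistical distribution), the share with one exchanged is 3 times p times the square of the unfilled share. This peaks at p of a third, so at 1.00 equiv, where this chance share 44.4% is my estimate of the best yield.

3. For the flask as charged I reckon the small share that remains near full uptake. I borrow the north run's last reading and assume the remainder is complex with two exchanged, which gives p = 94.3% and a chance share of 0.909%.

4. The weak link is chance itself, so I test it on the north reading at 2.50 h. Its 26% of complex with three exchanged gives p = 63.8% and a chance share of 25.1%, against 20% read. I keep 44.4%, with a margin of about that gap.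

5. The forecast says 1 equiv, 18% and 0.5%, holding of the complex with one exchanged that “its consumption is roughly 3–8 times faster than its formation”. Its peak is lower than mine.

6. The simulation gives 1.02 equiv, 50.4% and 0.102%.

    complex with one exchanged + incoming ligand → leaving ligand + complex with two exchanged (k = 0.0440 L mol⁻¹ min⁻¹)
    incoming ligand ⇌ dormant form (K = 1.40, k = 0.00640 min⁻¹)
    complex with two exchanged + incoming ligand → leaving ligand + complex with three exchanged (k = 0.0150 L mol⁻¹ min⁻¹)
    starting complex + incoming ligand → leaving ligand + complex with one exchanged (k = 0.0900 L mol⁻¹ min⁻¹)
    crystals ⇌ leaving ligand, rate k5*(cs5 - [leaving ligand]) while solid is left; crystals form when [leaving ligand] > cs5 (solubility = 0.0940 M, k = 5.00 min⁻¹)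

The second exchange has 0.49 of the rate constant of the first (a selectivity factor), less than the 0.667 of chance. The best yield stands 6 percentage points above 44.4% and 32 points above the forecast.

In the neighbour flask on 0.750 equiv, p is a quarter, so the chance share is 42.2%. That neighbour flask computes to 47.0% of complex with one exchanged after 3.00 d.

Readings and results are calculated from invented constants, noise included.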